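**Strategy**

The target is the diester of (2E,6E)-2,6-dimethylocta-2,6-dienedioic acid with two identical amino alcohol units, so everything rests on one bicyclic building block that is built on a preformed piperidine. Its cyclopentane ring (C4a–C5–C6–C7–C7a) is closed last, by aldol cyclodehydration of a piperidin-4-one whose C7a carries a 3-oxobutan-2-yl arm. The step exploits the 1,3-relationship between ring-fusion carbon C4a and oxygen-bearing C6: in the diketone precursor C4, C7a and C7 all lie alpha to a carbonyl group, so base sets their relative configuration while the ring forms. Hydrogenation, a resolving enzymatic reduction and a double Mitsunobu esterification complete the route.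

Key step: step 3

Remark: both amino alcohol units are the same (4S,4aR,6S,7R,7aS)-alcohol, so one building block is made once and used at both ester positions. Atom labels C1 to C7a follow the cyclopenta[c]pyridine numbering (N2; methyl groups on N2, C4 and C7; oxygen on C6; ring fusion at C4a and C7a) and are also used for the atoms of earlier intermediates that become these positions. "rac-" marks a racemate, drawn as the enantiomer that leads to the target.

**Route**

Step 1
Reactants: 1 3-nitrobutan-2-ol (mixture of diastereomers)
Product: 3 (E)-2-nitrobut-2-ene, via 3-nitrobutan-2-yl methanesulfonate 2 (not isolated)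
Conditions: MsCl, Et3N, CH2Cl2, 0 °C to rt; distillation
Reagents that add atoms: none
Why: Mesylation followed by E1cB elimination is the standard dehydration of a beta-nitro alcohol to the conjugated nitroalkene, and no stereocentre remains.

Step 2
Reactants: 4 1,3-dimethylpiperidin-4-one (racemic); 3 (E)-2-nitrobut-2-ene
Product: 7 1,3-dimethyl-5-(3-oxobutan-2-yl)piperidin-4-one (racemic; mixture of epimers), via lithium enolate 5 (not isolated), via lithium nitronate 6 (not isolated)
Conditions: LiN(i-Pr)2 (LDA), THF, −78 °C; then 3, −78 °C; then poured into 4 M aq. H2SO4, 0 °C; K2CO3 work-up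
Reagents that add atoms: water, O
Why: Kinetic deprotonation should take the less substituted CH2 alpha position, the enolate adds to the beta-carbon of the nitroalkene (Michael addition) and acid hydrolyses the nitronate to the ketone (Nef reaction); the alpha stereocentres form unselectively, which is harmless because all three are equilibrated in step 3.

Step 3
Reactants: 7 1,3-dimethyl-5-(3-oxobutan-2-yl)piperidin-4-one
Product: 9 rac-(4S,7R,7aR)-2,4,7-trimethyl-1,2,3,4,7,7a-hexahydro-6H-cyclopenta[c]pyridin-6-one, via aldol adduct 8 (not isolated)
Conditions: KOH (2%), EtOH/H2O, 60 °C, stopped when 7 is consumed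
Reagents that add atoms: none
Why: Hydroxide first equilibrates the three alpha stereocentres of 7, then the enolate of the methyl ketone (C5) adds to the ring carbonyl (C4a) and the aldol 8 loses water by E1cB, so that the conjugated cyclopentenone is the sink of an otherwise reversible system; this is the classical intramolecular aldol condensation of a 1,4-diketone to a cyclopent-2-enone. The cyclopentane ring closes through the C5–C4a bond in the 5-(enolendo)-exo-trig mode, which Baldwin's rules rank as slow but which operates routinely under reversible conditions because dehydration removes the aldol. No new stereocentre is formed (C4a becomes sp2); C4 and C7a are set by the preference of the 3,5-disubstituted piperidin-4-one for the cis-diequatorial arrangement, and C7 by the preference of its methyl group to sit trans to C1 on the new ring. The step needs chemoselectivity among the possible aldol pathways and a product that stays put: the only other ring-forming aldol (C4 enolate onto C6) gives a bridged aldol that cannot dehydrate into conjugation and reverts, and the moderate temperature and short exposure are chosen so that the enone does not move its double bond to C7=C7a through the dienolate.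

Step 4
Reactants: 9 rac-(4S,7R,7aR)-2,4,7-trimethyl-1,2,3,4,7,7a-hexahydro-6H-cyclopenta[c]pyridin-6-one
Product: 10 rac-(4S,4aR,7R,7aS)-2,4,7-trimethyloctahydro-6H-cyclopenta[c]pyridin-6-one
Conditions: H2 (1 atm), 10% Pd/C, EtOH, rt
Reagents that add atoms: none
Why: Heterogeneous syn hydrogenation of the trisubstituted enone should deliver hydrogen to C4a from the convex face that carries H7a and the axial H4, because the other face is covered by C1 and C3 of the piperidine chair and their axial hydrogens; this gives the cis-fused ketone with the C4 methyl, C5 and C7 all cis on the piperidine ring, while C7 keeps its methyl trans to C1 as the more stable alpha epimer.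

Step 5
Reactants: 10 rac-(4S,4aR,7R,7aS)-2,4,7-trimethyloctahydro-6H-cyclopenta[c]pyridin-6-one
Product: 11 (4S,4aR,6R,7R,7aS)-2,4,7-trimethyloctahydro-1H-cyclopenta[c]pyridin-6-ol
Conditions: ketoreductase (NADPH-dependent, chosen from a commercial panel), NADP+ (cat.), i-PrOH, potassium phosphate buffer pH 7, 30 °C, run to about half conversion; chromatography
Reagents that add atoms: none
Why: Enzymatic ketone reduction used as a kinetic resolution, in which a ketoreductase chosen by screening should reduce only the (4S,4aR,7R,7aS) enantiomer and add hydride to C6 from the exo face (the more open face, which also carries the C7 methyl) to set 6R with the hydroxyl trans to that methyl, while the mirror-image ketone stays unreduced and is removed by chromatography; protonated N-methyl bicyclic ketones are known substrates of this enzyme class (tropinone reduction).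

Step 6
Reactants: 12 geranyl acetate
Product: 13 (2E,6E)-8-hydroxy-3,7-dimethylocta-2,6-dien-1-yl acetate
Conditions: SeO2 (cat.), t-BuOOH, salicylic acid (cat.), CH2Cl2, rt
Reagents that add atoms: selenium dioxide, O=[Se]=O (oxygen carrier); tert-butyl hydroperoxide, CC(C)(C)OO (terminal oxygen source)
Why: Catalytic SeO2 allylic oxidation (Riley oxidation, ene reaction then 2,3-sigmatropic shift) should attack the (E)-methyl group of the more electron-rich terminal alkene with retention of E geometry, while the allylic acetate end is deactivated.

Step 7
Reactants: 13 (2E,6E)-8-hydroxy-3,7-dimethylocta-2,6-dien-1-yl acetate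
Product: 14 (2E,6E)-2,6-dimethylocta-2,6-diene-1,8-diol
Conditions: K2CO3, MeOH, rt
Reagents that add atoms: none
Why: Carbonate-catalysed transesterification with methanol removes the acetate without touching the allylic alcohols or the alkene geometry.

Step 8
Reactants: 14 (2E,6E)-2,6-dimethylocta-2,6-diene-1,8-diol
Product: 16 (2E,6E)-2,6-dimethylocta-2,6-dienedioic acid, via (2E,6E)-2,6-dimethylocta-2,6-dienedial 15 (not isolated)
Conditions: PhI(OAc)2, TEMPO (cat.), CH2Cl2, rt; then NaClO2, NaH2PO4, 2-methylbut-2-ene, t-BuOH/H2O, 0 °C to rt
Reagents that add atoms: sodium chlorite, [Na+].[O-]Cl=O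
Why: Oxoammonium (TEMPO) oxidation should convert both allylic alcohols to the enals without E/Z isomerisation, and the Pinnick oxidation then takes the aldehydes to the acids while 2-methylbut-2-ene scavenges HOCl so that the trisubstituted alkenes survive.

Step 9
Reactants: 11 (4S,4aR,6R,7R,7aS)-2,4,7-trimethyloctahydro-1H-cyclopenta[c]pyridin-6-ol (2.2 equiv); 16 (2E,6E)-2,6-dimethylocta-2,6-dienedioic acid
Product: 19 bis[(4S,4aR,6S,7R,7aS)-2,4,7-trimethyloctahydro-1H-cyclopenta[c]pyridin-6-yl] (2E,6E)-2,6-dimethylocta-2,6-dienedioate (CNP0240822.2), via C8 monoester 17 (not isolated), via C1 monoester 18 (not isolated)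
Conditions: PPh3, DIAD, THF, 0 °C to rt
Reagents that add atoms: none
Why: Double Mitsunobu esterification, in which each carboxylate of 16 displaces the alkoxyphosphonium ion of 11 at C6 by SN2 with inversion (6R to 6S) and so sets both ester stereocentres; the acid acts only as nucleophile and is never activated as an acyl donor, so the E-alkenes cannot deconjugate through a ketene, and the tertiary amines are tolerated.

**Compound list**

1 | 3-nitrobutan-2-ol (mixture of diastereomers) | CC(O)C(C)[N+](=O)[O-] | starting material
2 | 3-nitrobutan-2-yl methanesulfonate (not isolated) | CC(OS(C)(=O)=O)C(C)[N+](=O)[O-] | intermediate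
3 | (E)-2-nitrobut-2-ene | C/C=C(\C)[N+](=O)[O-] | intermediate
4 | 1,3-dimethylpiperidin-4-one (racemic) | CC1CN(C)CCC1=O | starting material
5 | lithium 1,3-dimethyl-1,2,3,6-tetrahydropyridin-4-olate (racemic; not isolated) | [Li+].[O-]C1=CCN(C)CC1C | intermediate
6 | lithium 3-(1,5-dimethyl-4-oxopiperidin-3-yl)butane-2-nitronate (mixture of epimers; not isolated) | [Li+].CC(C1CN(C)CC(C)C1=O)C(C)=[N+]([O-])[O-] | intermediate
7 | 1,3-dimethyl-5-(3-oxobutan-2-yl)piperidin-4-one (racemic; formed as a mixture of epimers at the three alpha-carbons; drawn as the (3R,5S,2'R) isomer that leads on) | CC(=O)[C@H](C)[C@H]1CN(C)C[C@@H](C)C1=O | intermediate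
8 | rac-(4R,4aS,7R,7aS)-4a-hydroxy-2,4,7-trimethyloctahydro-6H-cyclopenta[c]pyridin-6-one (aldol adduct; not isolated) | O=C1C[C@@]2(O)[C@H](CN(C)C[C@H]2C)[C@H]1C | intermediate
9 | rac-(4S,7R,7aR)-2,4,7-trimethyl-1,2,3,4,7,7a-hexahydro-6H-cyclopenta[c]pyridin-6-one | O=C1C=C2[C@H](CN(C)C[C@H]2C)[C@H]1C | intermediate
10 | rac-(4S,4aR,7R,7aS)-2,4,7-trimethyloctahydro-6H-cyclopenta[c]pyridin-6-one | O=C1C[C@H]2[C@H](CN(C)C[C@H]2C)[C@H]1C | intermediate
11 | (4S,4aR,6R,7R,7aS)-2,4,7-trimethyloctahydro-1H-cyclopenta[c]pyridin-6-ol (single enantiomer; hydroxyl trans to the C7 methyl) | O[C@@H]1C[C@H]2[C@H](CN(C)C[C@H]2C)[C@H]1C | intermediate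
12 | geranyl acetate, (2E)-3,7-dimethylocta-2,6-dien-1-yl acetate | CC(=O)OC/C=C(\C)CCC=C(C)C | starting material
13 | (2E,6E)-8-hydroxy-3,7-dimethylocta-2,6-dien-1-yl acetate | CC(=O)OC/C=C(\C)CC/C=C(\C)CO | intermediate
14 | (2E,6E)-2,6-dimethylocta-2,6-diene-1,8-diol | OC/C=C(\C)CC/C=C(\C)CO | intermediate
15 | (2E,6E)-2,6-dimethylocta-2,6-dienedial (not isolated) | O=C/C=C(\C)CC/C=C(\C)C=O | intermediate
16 | (2E,6E)-2,6-dimethylocta-2,6-dienedioic acid | OC(=O)/C=C(\C)CC/C=C(\C)C(=O)O | intermediate
17 | C8 monoester: (2E,6E)-2,6-dimethyl-8-oxo-8-{[(4S,4aR,6S,7R,7aS)-2,4,7-trimethyloctahydro-1H-cyclopenta[c]pyridin-6-yl]oxy}octa-2,6-dienoic acid (not isolated) | C/C(=C\C(=O)O[C@H]1C[C@H]2[C@H](CN(C)C[C@H]2C)[C@H]1C)CC/C=C(\C)C(=O)O | intermediate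
18 | C1 monoester: (2E,6E)-3,7-dimethyl-8-oxo-8-{[(4S,4aR,6S,7R,7aS)-2,4,7-trimethyloctahydro-1H-cyclopenta[c]pyridin-6-yl]oxy}octa-2,6-dienoic acid (not isolated) | C/C(=C\C(=O)O)CC/C=C(\C)C(=O)O[C@H]1C[C@H]2[C@H](CN(C)C[C@H]2C)[C@H]1C | intermediate
19 | bis[(4S,4aR,6S,7R,7aS)-2,4,7-trimethyloctahydro-1H-cyclopenta[c]pyridin-6-yl] (2E,6E)-2,6-dimethylocta-2,6-dienedioate (CNP0240822.2) | C/C(=C\C(=O)O[C@H]1C[C@H]2[C@H](CN(C)C[C@H]2C)[C@H]1C)CC/C=C(\C)C(=O)O[C@H]1C[C@H]2[C@H](CN(C)C[C@H]2C)[C@H]1C | target

**Count and risks**

Total step count: 9. Longest linear sequence: 6 steps (steps 1, 2, 3, 4, 5 and 9); the diacid branch is steps 6 to 8.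

The three steps most likely to fail:

Step 3. Under the equilibrating hydroxide the enone double bond may migrate toward the more substituted C7=C7a position through the dienolate, which would erase the C7a stereocentre and loosen the C4/ring-fusion relationship, or the cyclodehydration may stall at the aldol stage. The fallback sets out from 7 and comes back at 9. 7 is first equilibrated with Et3N in MeOH, then the methyl ketone is deprotonated kinetically (LDA, THF, −78 °C) and the enolate adds to the ring carbonyl on warming to −20 °C, giving the aldol 8, which is now isolated. Acylation with trifluoroacetic anhydride and pyridine (CH2Cl2, 0 °C) gives the tertiary trifluoroacetate F1, and DBU at 0 °C removes trifluoroacetate by E1cB toward the only acidic beta-hydrogens (C5), giving 9 without exposure to hot hydroxide.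

Step 4. Hydrogen delivery to C4a may show poor facial selectivity on the metal surface, since the C7 methyl group also sits on the convex face, or the amine may slow the catalyst. The fallback sets out from 9 and comes back at 10. Homogeneous conjugate reduction with [(Ph3P)CuH]6 (cat.) and PhMe2SiH in toluene at rt should add the bulky copper hydride to C4a from the equatorial direction and give the dimethylphenylsilyl enol ether F2. Hydrolysis with 1 M HCl in THF then gives 10.

Step 5. The enzyme may discriminate the two enantiomers of the ketone insufficiently, or show low activity on the protonated amine. The fallback sets out from 10 and comes back at 11. NaBH4 in MeOH at −20 °C should add hydride from the exo face, because the endo face of C6 lies over the piperidine ring and its axial C1–H, and give the racemic trans alcohol F3. Lipase-catalysed acylation (Candida antarctica lipase B, vinyl acetate, MTBE) is a well-established resolution of trans-2-alkylcycloalkanols and, by the Kazlauskas rule, should acylate the (6R,7R) enantiomer to the (6R)-acetate F4, which is separated from the unreacted mirror-image alcohol. Methanolysis (K2CO3, MeOH) gives 11.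

**Further compounds**

F1 | step 3 | trifluoroacetate of aldol 8, rac-2,4,7-trimethyl-6-oxooctahydro-4aH-cyclopenta[c]pyridin-4a-yl trifluoroacetate | O=C1C[C@@]2(OC(=O)C(F)(F)F)[C@H](CN(C)C[C@H]2C)[C@H]1C
F2 | step 4 | rac-6-[dimethyl(phenyl)silyloxy]-2,4,7-trimethyl-2,3,4,4a,7,7a-hexahydro-1H-cyclopenta[c]pyridine (silyl enol ether) | C[Si](C)(c1ccccc1)OC1=C[C@H]2[C@H](CN(C)C[C@H]2C)[C@H]1C
F3 | step 5 | rac-(4S,4aR,6R,7R,7aS)-2,4,7-trimethyloctahydro-1H-cyclopenta[c]pyridin-6-ol (racemate of 11) | O[C@@H]1C[C@H]2[C@H](CN(C)C[C@H]2C)[C@H]1C
F4 | step 5 | (4S,4aR,6R,7R,7aS)-2,4,7-trimethyloctahydro-1H-cyclopenta[c]pyridin-6-yl acetate | CC(=O)O[C@@H]1C[C@H]2[C@H](CN(C)C[C@H]2C)[C@H]1C
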